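What does a larger charge of second substrate do to the rate of making target in the flask at 10% conversion?

all flasks: starting material 0.11 M; second substrate 0.198 M

| charge | enzyme | impurity | remark |
|---|---|---|---|
| south | 22 µM | 37 µM | run made earlier |
| north-east | 86 µM | 37 µM | run made earlier |
| north | 43 µM | 18 µM | run made earlier |
| flask | 43 µM | 37 µM |  |

| run | time / s | target / % | starting material / % |
|---|---|---|---|
| south | 15.0 | 0.5 | 100.2 |
| south | 30.0 | 0.3 | 100.3 |
| south | 50.0 | 0.1 | 100.5 |
| south | 60.0 | 0 | 100.2 |
| south | 80.0 | 0.7 | 98.9 |
| south | 90.0 | 0.7 | 99.3 |
| south | 120 | 0 | 99.7 |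
| north-east | 10.0 | 8.9 | 92.0 |
| north-east | 15.0 | 12.0 | 87.3 |
| north-east | 20.0 | 16.0 | 84.5 |
| north-east | 30.0 | 23.5 | 77.1 |
| north-east | 50.0 | 35.0 | 65.6 |
| north-east | 80.0 | 48.5 | 51.5 |
| north-east | 120 | 63.5 | 36.2 |
| north | 10.0 | 4.5 | 95.4 |
| north | 20.0 | 7.9 | 91.5 |
| north | 30.0 | 12.1 | 87.4 |
| north | 60.0 | 21.9 | 77.8 |
| north | 120 | 37.9 | 62.2 |

(each reading ± 0.5 percentage points)

- no earlier run changes the charge of second substrate; that part of a forecast is a guess

1. apparent order in second substrate when 10% of the starting material are converted (percent change of the rate of making target for one percent more second substrate charged)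
2. factor on the rate of making target when 10% of the starting material are converted if second substrate is charged twice over

First I ask how much enzyme works. South's target stays at 0.7% or below, close to the scatter of 0.5 percentage points, and its enzyme charge of 22 µM is smaller than its impurity charge of 37 µM. So I take impurity as removing enzyme one to one and write its balance. In the flask, impurity is the limiting reagent of that titration. This leaves 6.00 µM of working enzyme W, the enzyme charged minus the impurity charged.

Does target follow W? North-east has 49.0 µM and north has 25.0 µM, a ratio of 1.96. At 30.0 s, their targets stand at 23.5% and 12.1%, a ratio of 1.94. So in these two runs it does, within the scatter of the readings.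

How long does the flask need? North reaches 12.1% in 30.0 s. Scaling by W at a steady rate, I reckon the flask reaches 10% in about 1.72 min. That is longer than the 15.0 s by which north-east has passed it.

W gives me this time, but not the order. No run changes the charge of second substrate, so my order stays a guess.

The forecast gives 0.25 and 1.17, and says “I therefore guess a small order, with a wide range”.

The flask gives an order of 0.76 and a factor of 1.59, both higher than the forecast.

    starting material + enzyme ⇌ starting complex (K = 22.0 /M, k = 48000 /M/s)
    second substrate + starting complex ⇌ ternary complex (K = 3.70 /M, k = 5200 /M/s)
    ternary complex → enzyme + target (k = 57.0 /s)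
    enzyme + impurity → spent catalyst (k = 2.10 × 10⁵ /M/s)
    2 second substrate → self-condensation product (k = 0.0120 /M/s)

At 2.00 min in the flask, unbound second substrate stands at 60% of its charge, while starting material stands at 89% of its own. In the flask, W is 14.0% of the enzyme charged. At that time in the flask, starting complex, ternary complex and enzyme add up to 14.0%, and spent catalyst stands at 86.0%.

(The runs were generated by integration with constants of no real substance.)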